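## Retrosynthetic overview

1. The target ⇐ its tetronate O-methyl ether ⇐ the corresponding tert-butyl ester, by two deprotections at the very end.
2. Ring A (13-membered carbocycle) and ring B (spiro-cyclohexene) are formed together and last, by a catalyst-controlled intramolecular Diels–Alder reaction of a 3-acyl-5-methylidene tetronate onto a 2-alkoxycarbonyl-1,3-diene; ring C (the tetronate) is bought as methyl tetronate.
3. Linear precursor ⇐ C3-lithiated 4-methoxy-5-methylidenefuranone + (Z)-Weinreb enamide; diene ⇐ Suzuki coupling of an (E)-alkenylboronate with an α-iodo crotonate made by ynoate syn-hydrostannation.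
4. (Z)-2-methyl-enoyl unit ⇐ (Z)-selective iodo-olefination and aminocarbonylation; carbon chain ⇐ copper-catalysed sp3–sp3 coupling.
5. The syn-1,3-dimethyl array ⇐ organocatalytic desymmetrising methanolysis of meso-2,4-dimethylglutaric anhydride.

Assumption: the numbered starting materials (including the meso anhydride and tert-butyl but-2-ynoate) are purchasable; (DHQD)2AQN is taken to open the anhydride in the sense drawn (otherwise its pseudo-enantiomer (DHQ)2AQN is used); the target is treated as the enol tautomer written in the given SMILES.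

## Route

Step 1
Reactants: 1 meso-2,4-dimethylglutaric anhydride, (3R,5S)-3,5-dimethyloxane-2,6-dione
Product: 2 (2S,4R)-5-methoxy-2,4-dimethyl-5-oxopentanoic acid
Conditions: MeOH (10 equiv), (DHQD)2AQN (hydroquinidine anthraquinone-1,4-diyl diether, 20 mol%), Et2O, −40 °C
Reagents that add atoms: methanol (SMILES CO)
Why: Cinchona-alkaloid (general-base) catalysed desymmetrising alcoholysis of a meso anhydride; the catalyst sends methanol to one of the two enantiotopic carbonyls, which fixes the absolute configuration of both methyl-bearing centres (their syn relationship comes from the meso substrate).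

Step 2
Reactants: 2 (2S,4R)-5-methoxy-2,4-dimethyl-5-oxopentanoic acid
Product: 3 methyl (2R,4S)-5-hydroxy-2,4-dimethylpentanoate
Conditions: BH3·THF (1.3 equiv), THF, −10 °C to rt; aqueous work-up, used crude
Reagents that add atoms: none
Why: Chemoselective borane reduction of a carboxylic acid beside an ester (acyloxyborane pathway); no stereocentre is touched.

Step 3
Reactants: 3 methyl (2R,4S)-5-hydroxy-2,4-dimethylpentanoate
Product: 4 methyl (2R,4S)-5-iodo-2,4-dimethylpentanoate
Conditions: I2, PPh3, imidazole, CH2Cl2, 0 °C
Reagents that add atoms: iodine (SMILES [I][I])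
Why: Appel-type iodination (SN2 at the primary carbon) leaves both stereocentres untouched, and immediate conversion prevents δ-lactonisation of 3.

Step 4
Reactants: 4 methyl (2R,4S)-5-iodo-2,4-dimethylpentanoate; 5 but-3-en-1-ylmagnesium bromide
Product: 6 methyl (2R,4R)-2,4-dimethylnon-8-enoate
Conditions: Li2CuCl4 (5 mol%), THF–NMP, −20 to 0 °C, slow addition of 5
Reagents that add atoms: none
Why: Kochi-type copper-catalysed sp3–sp3 cross-coupling of a primary alkyl iodide with a Grignard reagent is much faster at low temperature than addition to the hindered α-branched ester.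

Step 5
Reactants: 6 methyl (2R,4R)-2,4-dimethylnon-8-enoate
Product: 7 (2R,4R)-2,4-dimethylnon-8-enal
Conditions: i-Bu2AlH (1.05 equiv), CH2Cl2, −78 °C; MeOH, then aq. potassium sodium tartrate; used crude
Reagents that add atoms: none
Why: Partial ester reduction through the aluminium hemiacetal that is stable at −78 °C; the non-basic work-up keeps the α-centre intact.

Step 6
Reactants: 7 (2R,4R)-2,4-dimethylnon-8-enal; 8 ethyltriphenylphosphonium iodide
Product: 12 (2Z,4R,6R)-2-iodo-4,6-dimethylundeca-2,10-diene, via ethylidenetriphenylphosphorane 9 (not isolated), via (1-iodoethyl)triphenylphosphonium iodide 10 (not isolated), via (1-iodoethylidene)triphenylphosphorane 11 (not isolated)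
Conditions: 8, n-BuLi, THF, rt; I2, −78 °C; NaN(SiMe3)2, −20 °C; then 7, −78 to −20 °C
Reagents that add atoms: iodine (SMILES [I][I])
Why: Stork–Zhao-type Wittig olefination with an α-iodo ylide is kinetically Z-selective (iodine cis to the chain), giving the trisubstituted (Z)-vinyl iodide that carries the enone geometry of the target.

Step 7
Reactants: 12 (2Z,4R,6R)-2-iodo-4,6-dimethylundeca-2,10-diene
Product: 13 (2Z,4R,6R)-N-methoxy-N,2,4,6-tetramethylundeca-2,10-dienamide
Conditions: CO (1 atm), MeNHOMe·HCl (1.5 equiv), Pd(OAc)2 (5 mol%), Xantphos (6 mol%), Et3N (3 equiv), toluene, 70 °C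
Reagents that add atoms: carbon monoxide (SMILES [C-]#[O+]); N,O-dimethylhydroxylamine hydrochloride (SMILES CNOC.Cl)
Why: Palladium-catalysed aminocarbonylation of an alkenyl iodide; oxidative addition and CO insertion retain the alkene geometry, so the acyl group ends up cis to the chain.

Step 8
Reactants: 13 (2Z,4R,6R)-N-methoxy-N,2,4,6-tetramethylundeca-2,10-dienamide; 14 4,4,5,5-tetramethyl-2-vinyl-1,3,2-dioxaborolane (vinylboronic acid pinacol ester)
Product: 15 (2Z,4R,6R,10E)-N-methoxy-N,2,4,6-tetramethyl-11-(4,4,5,5-tetramethyl-1,3,2-dioxaborolan-2-yl)undeca-2,10-dienamide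
Conditions: 14 (3 equiv), RuCl2(=CHPh)(PCy3)(H2IMes) (second-generation Grubbs catalyst, 5 mol%), CH2Cl2, 40 °C
Reagents that add atoms: none
Why: Olefin cross-metathesis of a terminal alkene with vinyl-Bpin is E-selective, and the trisubstituted (Z)-enamide is inert to the catalyst.

Step 9
Reactants: 16 tert-butyl but-2-ynoate
Product: 18 tert-butyl (E)-2-iodobut-2-enoate, via tert-butyl (E)-2-(tributylstannyl)but-2-enoate 17 (not isolated)
Conditions: Bu3SnH (1.05 equiv), Pd(PPh3)4 (2 mol%), THF, 0 °C; then I2, 0 °C; aq. KF work-up
Reagents that add atoms: iodine (SMILES [I][I]); tributylstannane (SMILES CCCC[SnH](CCCC)CCCC; its tin is present in 17 only)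
Why: Palladium-catalysed syn-hydrostannation of an ynoate puts tin on the α-carbon with hydrogen cis to it, and iododestannylation with retention gives the α-iodo enoate whose methyl is cis to the ester (the later "outside" diene substituent).

Step 10
Reactants: 15 (2Z,4R,6R,10E)-alkenylboronate; 18 tert-butyl (E)-2-iodobut-2-enoate
Product: 19 tert-butyl (2Z,3E,8R,10R,11Z)-2-ethylidene-13-[methoxy(methyl)amino]-8,10,12-trimethyl-13-oxotrideca-3,11-dienoate
Conditions: PdCl2(dppf) (5 mol%), K3PO4 (3 equiv), THF–H2O, rt; product kept cold and used promptly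
Reagents that add atoms: none
Why: Suzuki–Miyaura coupling proceeds with retention at both alkenyl partners and therefore delivers the 2-alkoxycarbonyl-1,3-diene with both terminal substituents outside.

Step 11
Reactants: 20 4-methoxyfuran-2(5H)-one (methyl tetronate); 21 N,N-dimethylmethyleneiminium iodide (Eschenmoser's salt)
Product: 23 5-[(dimethylamino)methyl]-4-methoxyfuran-2(5H)-one (racemic), via lithium 4-methoxyfuran-2-olate 22 (not isolated)
Conditions: LiN(i-Pr)2 (LDA), THF, −78 °C; then 21, −78 to 0 °C
Reagents that add atoms: none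
Why: γ-Deprotonation gives the 2-oxidofuran (vinylogous enolate), which undergoes a Mannich reaction at C5.

Step 12
Reactants: 23 5-[(dimethylamino)methyl]-4-methoxyfuran-2(5H)-one
Product: 25 4-methoxy-5-methylidenefuran-2(5H)-one, via trimethylammonium iodide 24 (not isolated)
Conditions: MeI, MeOH, rt; then aq. NaHCO3, CH2Cl2, rt
Reagents that add atoms: iodomethane (SMILES CI; its methyl group is present in 24 only)
Why: Quaternisation followed by E1cB (Hofmann-type) loss of trimethylamine gives the achiral exocyclic methylene dienophile.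

Step 13
Reactants: 25 4-methoxy-5-methylidenefuran-2(5H)-one; 19 diene Weinreb amide
Product: 27 3-[(2Z,4R,6R,10E,12Z)-12-(tert-butoxycarbonyl)-2,4,6-trimethyltetradeca-2,10,12-trienoyl]-4-methoxy-5-methylidenefuran-2(5H)-one, via 3-lithio-4-methoxy-5-methylidenefuran-2(5H)-one 26 (not isolated)
Conditions: 25 (1.5 equiv), LiN(i-Pr)2, THF, −78 °C; then 19, −78 to −40 °C; AcOH quench at −78 °C
Reagents that add atoms: none
Why: C3 vinyl lithiation (C5 is blocked) followed by Weinreb ketone synthesis; the chelated tetrahedral intermediate prevents over-addition and the amide is far more electrophilic than the hindered tert-butyl dienoate.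

Step 14
Reactants: 27 linear 3-acyl-5-methylidene tetronate
Product: 28 tert-butyl ester / tetronate 4-O-methyl ether of the target (chain CHMe centres R,R; ring-B CH bearing the chain S; ring-B CHMe S; spiro carbon S; (Z)-enone in ring A)
Conditions: IDPi [BINOL-derived imidodiphosphorimidate, 3,3'-bis(3,5-(CF3)2C6H3), N-triflyl core] (10 mol%), toluene (0.002 M), 4 Å MS, −20 °C to rt
Reagents that add atoms: none
Why: Proposed new method: chiral Brønsted-acid-catalysed, catalyst-controlled macrocyclising intramolecular Diels–Alder reaction. The acidic proton of the confined IDPi bridges the acyl and lactone carbonyls that flank C3 of the tetronate, lowering the LUMO of the cross-conjugated 5-methylidene so the [4+2] runs where the thermal background is negligible, and the chiral anion blocks one face of the exocyclic alkene. With the C4 enol-ether arm endo under the diene and both diene substituents outside, the chain, the ring methyl and the C4 arm become cis (three new stereocentres, rings A and B in one step), the catalyst antipode being the one that gives the spiro centre S relative to the fixed R,R chain. Closest known reaction types: the thermal or La(OTf)3-promoted intramolecular Diels–Alder of 3-acyl-5-methylidene tetronates (abyssomicin-type spirotetronates) and IDPi-catalysed Diels–Alder reactions of simple α,β-unsaturated carbonyl compounds.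

Step 15
Reactants: 28 tert-butyl ester / tetronate 4-O-methyl ether of the target
Product: 29 tetronate 4-O-methyl ether of the target (free carboxylic acid; same configuration)
Conditions: TFA–CH2Cl2 (1:4), 0 °C to rt; evaporate with toluene; used crude
Reagents that add atoms: none
Why: Acidolysis of the tert-butyl ester by alkyl–oxygen cleavage (tert-butyl cation, loss of 2-methylpropene); the methyl vinylogous ester, the (Z)-enone and all stereocentres are untouched under these anhydrous conditions.

Step 16
Reactants: 29 tetronate 4-O-methyl ether of the target (free carboxylic acid)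
Product: 30 target
Conditions: LiCl (10 equiv), DMSO, 50 °C; dilute HCl work-up
Reagents that add atoms: none
Why: Krapcho-type SN2 demethylation of the vinylogous methyl ester by chloride (the 3-acyl tetronate anion is the leaving group), as established for 3-acyl-4-methoxy spirotetronates; no stereocentre or alkene geometry is affected, and acidification gives the enol tautomer drawn.

## Compound list

1 | meso-2,4-dimethylglutaric anhydride, (3R,5S)-3,5-dimethyloxane-2,6-dione | O=C1[C@H](C)C[C@H](C)C(=O)O1 | starting material
2 | (2S,4R)-5-methoxy-2,4-dimethyl-5-oxopentanoic acid | COC(=O)[C@H](C)C[C@H](C)C(=O)O | intermediate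
3 | methyl (2R,4S)-5-hydroxy-2,4-dimethylpentanoate | COC(=O)[C@H](C)C[C@H](C)CO | intermediate
4 | methyl (2R,4S)-5-iodo-2,4-dimethylpentanoate | COC(=O)[C@H](C)C[C@H](C)CI | intermediate
5 | but-3-en-1-ylmagnesium bromide | C=CCC[Mg]Br | starting material
6 | methyl (2R,4R)-2,4-dimethylnon-8-enoate | COC(=O)[C@H](C)C[C@H](C)CCCC=C | intermediate
7 | (2R,4R)-2,4-dimethylnon-8-enal | O=C[C@H](C)C[C@H](C)CCCC=C | intermediate
8 | ethyltriphenylphosphonium iodide | CC[P+](c1ccccc1)(c1ccccc1)c1ccccc1.[I-] | starting material
9 | ethylidenetriphenylphosphorane | CC=P(c1ccccc1)(c1ccccc1)c1ccccc1 | intermediate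
10 | (1-iodoethyl)triphenylphosphonium iodide (racemic) | CC(I)[P+](c1ccccc1)(c1ccccc1)c1ccccc1.[I-] | intermediate
11 | (1-iodoethylidene)triphenylphosphorane | CC(I)=P(c1ccccc1)(c1ccccc1)c1ccccc1 | intermediate
12 | (2Z,4R,6R)-2-iodo-4,6-dimethylundeca-2,10-diene | C/C(I)=C/[C@H](C)C[C@H](C)CCCC=C | intermediate
13 | (2Z,4R,6R)-N-methoxy-N,2,4,6-tetramethylundeca-2,10-dienamide | CON(C)C(=O)/C(C)=C\[C@H](C)C[C@H](C)CCCC=C | intermediate
14 | 4,4,5,5-tetramethyl-2-vinyl-1,3,2-dioxaborolane | C=CB1OC(C)(C)C(C)(C)O1 | starting material
15 | (2Z,4R,6R,10E)-N-methoxy-N,2,4,6-tetramethyl-11-(4,4,5,5-tetramethyl-1,3,2-dioxaborolan-2-yl)undeca-2,10-dienamide | CON(C)C(=O)/C(C)=C\[C@H](C)C[C@H](C)CCC/C=C/B1OC(C)(C)C(C)(C)O1 | intermediate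
16 | tert-butyl but-2-ynoate | CC#CC(=O)OC(C)(C)C | starting material
17 | tert-butyl (E)-2-(tributylstannyl)but-2-enoate | C/C=C(/[Sn](CCCC)(CCCC)CCCC)C(=O)OC(C)(C)C | intermediate
18 | tert-butyl (E)-2-iodobut-2-enoate (methyl cis to the ester) | C/C=C(/I)C(=O)OC(C)(C)C | intermediate
19 | tert-butyl (2Z,3E,8R,10R,11Z)-2-ethylidene-13-[methoxy(methyl)amino]-8,10,12-trimethyl-13-oxotrideca-3,11-dienoate | CON(C)C(=O)/C(C)=C\[C@H](C)C[C@H](C)CCC/C=C/C(=C/C)C(=O)OC(C)(C)C | intermediate
20 | 4-methoxyfuran-2(5H)-one (methyl tetronate) | COC1=CC(=O)OC1 | starting material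
21 | N,N-dimethylmethyleneiminium iodide | C[N+](C)=C.[I-] | starting material
22 | lithium 4-methoxyfuran-2-olate | [Li+].[O-]c1cc(OC)co1 | intermediate
23 | 5-[(dimethylamino)methyl]-4-methoxyfuran-2(5H)-one (racemic) | COC1=CC(=O)OC1CN(C)C | intermediate
24 | [(3-methoxy-5-oxo-2,5-dihydrofuran-2-yl)methyl]trimethylammonium iodide (racemic) | COC1=CC(=O)OC1C[N+](C)(C)C.[I-] | intermediate
25 | 4-methoxy-5-methylidenefuran-2(5H)-one | COC1=CC(=O)OC1=C | intermediate
26 | 3-lithio-4-methoxy-5-methylidenefuran-2(5H)-one | COC1=C([Li])C(=O)OC1=C | intermediate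
27 | 3-[(2Z,4R,6R,10E,12Z)-12-(tert-butoxycarbonyl)-2,4,6-trimethyltetradeca-2,10,12-trienoyl]-4-methoxy-5-methylidenefuran-2(5H)-one | COC1=C(C(=O)/C(C)=C\[C@H](C)C[C@H](C)CCC/C=C/C(=C/C)C(=O)OC(C)(C)C)C(=O)OC1=C | intermediate
28 | tert-butyl ester / tetronate 4-O-methyl ether of the target (chain CHMe R,R; ring-B CH S; ring-B CHMe S; spiro carbon S; (Z)-enone) | O=C1/C(C)=C\[C@H](C)C[C@H](C)CCC[C@H]2C=C(C(=O)OC(C)(C)C)[C@@H](C)C[C@]23OC(=O)C1=C3OC | intermediate
29 | tetronate 4-O-methyl ether of the target (free carboxylic acid; same configuration) | O=C1/C(C)=C\[C@H](C)C[C@H](C)CCC[C@H]2C=C(C(=O)O)[C@@H](C)C[C@]23OC(=O)C1=C3OC | intermediate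
30 | target | CC1=C/[C@H](C)C[C@H](C)CCC[C@H]2C=C(C(=O)O)[C@@H](C)C[C@]23OC(=O)\C(=C\1O)C3=O | target

## Step count and risks

Total step count: 16. Longest linear sequence: 13 (steps 1–8, 10, 13, 14, 15, 16).

Most likely to fail:

Step 14 (the proposed new reaction). Risks are insufficient activation, weak facial control, or acid-induced side reactions (early loss of the tert-butyl group, Z/E isomerisation, or Nazarov-type closure of the cross-conjugated dienone). The fallback gives up catalyst control and uses known chemistry. It sets out from 27 and comes back at 28: the macrocyclising intramolecular Diels–Alder reaction is run thermally or with La(OTf)3 (toluene, 0.002 M, BHT, 80–100 °C), as is established for 3-acyl-5-methylidene tetronates. Facial selectivity is then left to the substrate (the macrocyclic tether and the two methyl-bearing centres) and the diastereomers are separated by preparative chromatography. It makes no new compound (F0).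

Step 13. Risks are slow acylation of the hindered (Z)-Weinreb amide at the low temperature that 26 tolerates, or decomposition of 26. The fallback sets out from 19 and comes back at 27 by the aldehyde addition–oxidation sequence that is established for lithiated tetronates. i-Bu2AlH (THF, −78 °C) reduces the Weinreb amide of 19 to the (Z)-enal tert-butyl (2Z,3E,8R,10R,11Z)-2-ethylidene-8,10,12-trimethyl-13-oxotrideca-3,11-dienoate F3. 1,2-Addition of 26 at −78 °C gives the carbinol tert-butyl (2Z,3E,8R,10R,11Z)-2-ethylidene-13-hydroxy-13-(4-methoxy-5-methylidene-2-oxo-2,5-dihydrofuran-3-yl)-8,10,12-trimethyltrideca-3,11-dienoate F4 (both carbinol epimers, which does not matter). Dess–Martin periodinane (CH2Cl2, NaHCO3, 0 °C) then gives 27.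

Step 6. Risks are modest yield and incomplete Z-selectivity of the iodo-olefination. The fallback sets out from 7 and comes back at 13 through an ester instead of a vinyl iodide. Achiral methyl bis(2,2,2-trifluoroethyl)phosphonoacetate is C-methylated (KOt-Bu, MeI, THF) to methyl 2-[bis(2,2,2-trifluoroethoxy)phosphoryl]propanoate F1. Still–Gennari olefination of 7 with F1 (KN(SiMe3)2, 18-crown-6, THF, −78 °C) gives methyl (2Z,4R,6R)-2,4,6-trimethylundeca-2,10-dienoate F2. MeNHOMe·HCl with i-PrMgCl (THF, −20 °C) converts F2 into 13.

## Further compounds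

F1 | step 6 | methyl 2-[bis(2,2,2-trifluoroethoxy)phosphoryl]propanoate (racemic) | COC(=O)C(C)P(=O)(OCC(F)(F)F)OCC(F)(F)F
F2 | step 6 | methyl (2Z,4R,6R)-2,4,6-trimethylundeca-2,10-dienoate | COC(=O)/C(C)=C\[C@H](C)C[C@H](C)CCCC=C
F3 | step 13 | tert-butyl (2Z,3E,8R,10R,11Z)-2-ethylidene-8,10,12-trimethyl-13-oxotrideca-3,11-dienoate | O=C/C(C)=C\[C@H](C)C[C@H](C)CCC/C=C/C(=C/C)C(=O)OC(C)(C)C
F4 | step 13 | tert-butyl (2Z,3E,8R,10R,11Z)-2-ethylidene-13-hydroxy-13-(4-methoxy-5-methylidene-2-oxo-2,5-dihydrofuran-3-yl)-8,10,12-trimethyltrideca-3,11-dienoate (both C13 epimers) | COC1=C(C(O)/C(C)=C\[C@H](C)C[C@H](C)CCC/C=C/C(=C/C)C(=O)OC(C)(C)C)C(=O)OC1=C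
F0 | step 14 | none | none
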